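**Strategy.** The route rests on a formal [3+3] annulation that builds ring B (the cyclohexene carrying the tertiary alcohol) onto a preformed, enantiopure bicyclo[3.2.0]heptane (rings A and D). It exploits the fact that the cyclobutane carbon C7 and the cyclopentane carbon C2, both bonded to ring-fusion carbon C1, are each alpha to a carbonyl group (C6, C3): as silyl enol ether and enol acetate they form a 1,3-bis-nucleophile. One TiCl4-mediated operation joins C7 to the beta-carbon and C2 to the carbonyl carbon of a beta-ethoxyvinyl alkynyl ketone, setting three stereocentres. Ring C follows by ring-closing metathesis; the octyl chain by alkyl–alkyl cross-coupling.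

Key step: step 6

Remark: (1R,5S)-bicyclo[3.2.0]hept-2-en-6-one (1) is taken as the commercial single enantiomer; core locants C1–C7 follow the numbering of 1, and the rings are lettered A (cyclobutane), B (cyclohexene with the tertiary alcohol), C (cyclohexene with the acid), D (cyclopentane).

Step 1
Reactants: 1 (1R,5S)-bicyclo[3.2.0]hept-2-en-6-one
Product: 2 2-exo-bromo-3-endo-hydroxybicyclo[3.2.0]heptan-6-one
Conditions: NBS, acetone/H2O, 0 °C to rt
Reagents that add atoms: N-bromosuccinimide, O=C1CCC(=O)N1Br; water, O
Why: Bromohydrin formation, in which the bromonium ion should form on the convex face and water should open it at C3 from the concave face, placing bromine on C2 and oxygen on C3.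

Step 2
Reactants: 2 2-exo-bromo-3-endo-hydroxybicyclo[3.2.0]heptan-6-one
Product: 3 2-exo-bromobicyclo[3.2.0]heptane-3,6-dione
Conditions: Dess–Martin periodinane, NaHCO3, CH2Cl2, 0 °C
Reagents that add atoms: none
Why: Dess–Martin oxidation under buffered, non-enolizing conditions should give the alpha-bromo ketone without loss of bromide.

Step 3
Reactants: 3 2-exo-bromobicyclo[3.2.0]heptane-3,6-dione
Product: 4 3-acetoxybicyclo[3.2.0]hept-2-en-6-one
Conditions: Zn dust, Ac2O, NaOAc, 0 °C to rt
Reagents that add atoms: acetic anhydride, CC(=O)OC(C)=O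
Why: Reductive enol acetylation, in which zinc inserts into the activated C–Br bond and the regiodefined zinc enolate is O-acylated by the anhydride, fixing the enol double bond at C2=C3.

Step 4
Reactants: 4 3-acetoxybicyclo[3.2.0]hept-2-en-6-one
Product: 5 3-acetoxy-6-(trimethylsilyloxy)bicyclo[3.2.0]hepta-2,6-diene
Conditions: TMSOTf, Et3N, CH2Cl2, 0 °C
Reagents that add atoms: trimethylsilyl trifluoromethanesulfonate, C[Si](C)(C)OS(=O)(=O)C(F)(F)F
Why: Soft enolization of the only ketone, which can enolize only toward C7 because C5 is a bridgehead, should give the cyclobutenyl silyl enol ether.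

Step 5
Reactants: 6 (E)-3-ethoxyacryloyl chloride; 7 ethynyltrimethylsilane
Product: 8 (E)-1-ethoxy-5-(trimethylsilyl)pent-1-en-4-yn-3-one
Conditions: PdCl2(PPh3)2 (cat.), CuI (cat.), Et3N, THF, rt
Reagents that add atoms: none
Why: Acyl Sonogashira coupling of an acid chloride with a terminal alkyne should give the alkynyl ketone, the silyl group blocking the alkyne terminus.

Step 6
Reactants: 5 3-acetoxy-6-(trimethylsilyloxy)bicyclo[3.2.0]hepta-2,6-diene; 8 (E)-1-ethoxy-5-(trimethylsilyl)pent-1-en-4-yn-3-one
Product: 10 tricyclic keto acetate of rings A/B/D, via ene-dione enol acetate 9 (not isolated)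
Conditions: TiCl4 (2.2 equiv), CH2Cl2, −78 to −20 °C; aq. NaHCO3
Reagents that add atoms: none
Why: Proposed new method: TiCl4 activates vinylogous ester 8, the silyl enol ether (a far stronger π-nucleophile than the enol acetate) attacks its beta-carbon through C7 and loss of ethoxide gives ene-dione 9, whose doubly activated C7–H and Lewis-acid-bound enone should equilibrate (C7 epimer, E/Z) to the cis-fusing Z isomer; the enol acetate carbon C2 then adds to the titanium-bound ketone and the acetyl group shifts to the new alkoxide through a six-membered acetoxonium ion. The closest known reaction types are the TiCl4-mediated formal [3+3] cyclization of 1,3-bis(silyl enol ethers) with 3-alkoxy-2-en-1-ones and the Mukaiyama aldol addition of enol acetates. Ring B closes in the second event by a 6-(enolexo)-exo-trig aldol-type addition. C7 and C2 are fixed by the ring fusion, since a six-membered ring can span them only across the concave face, so both new bonds are endo and both hydrogens exo; the carbinol centre is fixed by the titanium-bound oxygen taking the open convex side while the slim alkynyl group points to the concave side. The step needs orientation selectivity (C7 to the beta-carbon, C2 to the carbonyl carbon), secured by the reactivity gap between the two enol derivatives and by the fact that only the C2-to-carbonyl closure gives a six-membered ring.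

Step 7
Reactants: 10 tricyclic keto acetate of rings A/B/D
Product: 11 endo-cyclobutanol
Conditions: NaBH4, MeOH/CH2Cl2, −78 °C
Reagents that add atoms: none
Why: Chemoselective borohydride reduction, the strained cyclobutanone reacting much faster than the hindered cyclopentanone, with hydride from the convex face (this carbinol configuration is later erased).

Step 8
Reactants: 11 endo-cyclobutanol
Product: 12 exo-cyclobutyl iodide
Conditions: I2, PPh3, imidazole, toluene, 70 °C
Reagents that add atoms: iodine, II
Why: Garegg–Samuelsson (Appel-type) iodination, in which iodide displaces the alkoxyphosphonium group from the convex face with inversion.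

Step 9
Reactants: 12 exo-cyclobutyl iodide; 13 n-octylzinc bromide
Product: 14 exo-octyl tricyclic keto acetate
Conditions: Ni(cod)2 (cat.), s-Bu-Pybox (cat.), DMA, rt
Reagents that add atoms: none
Why: Nickel-catalysed alkyl–alkyl Negishi coupling through a cyclobutyl radical that should be captured on the convex face, so the octyl group ends exo, trans to both neighbouring ring bonds, whatever the iodide configuration.

Step 10
Reactants: 14 exo-octyl tricyclic keto acetate
Product: 16 exo-aldehyde, via methyl enol ether 15 (not isolated)
Conditions: MeOCH2PPh3Cl, KHMDS, THF, −78 to 0 °C; then PPTS, acetone/H2O, 40 °C; then DBU (cat.), CH2Cl2, rt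
Reagents that add atoms: (methoxymethyl)triphenylphosphonium chloride, COC[P+](c1ccccc1)(c1ccccc1)c1ccccc1.[Cl-]; water, O
Why: Wittig methoxymethylenation, mild enol ether hydrolysis and base equilibration of the epimerizable aldehyde should give the exo-formyl isomer, trans to the bulky C2 substituent (thermodynamic control), which sets C3.

Step 11
Reactants: 16 exo-aldehyde
Product: 17 vinyl carbinol (epimer mixture)
Conditions: vinylmagnesium bromide (1.2 equiv), THF, −78 °C
Reagents that add atoms: vinylmagnesium bromide, C=C[Mg]Br
Why: Grignard 1,2-addition to the aldehyde at low temperature should spare the tertiary acetate, and the carbinol configuration is erased in the next step.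

Step 12
Reactants: 17 vinyl carbinol (epimer mixture)
Product: 18 vinyl ketone
Conditions: Dess–Martin periodinane, NaHCO3, CH2Cl2, 0 °C
Reagents that add atoms: none
Why: Dess–Martin oxidation of the secondary allylic alcohol converges both epimers on one vinyl ketone.

Step 13
Reactants: 18 vinyl ketone
Product: 20 diol alkyne, via allylic alcohol acetate 19 (not isolated)
Conditions: NaBH4, CeCl3·7H2O, MeOH, −78 °C; then K2CO3, rt to 40 °C
Reagents that add atoms: none
Why: Luche 1,2-reduction under Felkin–Anh control (hydride anti to the C2 ring carbon) should set the carbinol centre, and carbonate in methanol then removes the alkynyl silyl group and the tertiary acetate.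

Step 14
Reactants: 20 diol alkyne
Product: 21 hydroxy acrylate
Conditions: Pd(OAc)2 (cat.), 2-(diphenylphosphino)pyridine, CH3SO3H (cat.), CO (10 bar), MeOH, 45 °C
Reagents that add atoms: carbon monoxide, [C-]#[O+]; methanol, CO
Why: Palladium-catalysed Markovnikov hydromethoxycarbonylation of the terminal alkyne should give the 2-substituted methyl acrylate.

Step 15
Reactants: 21 hydroxy acrylate
Product: 22 methyl ester of the target
Conditions: second-generation Grubbs catalyst (5 mol %), toluene, 80 °C
Reagents that add atoms: none
Why: Ring-closing metathesis between the acrylate and the vinyl carbinol should close six-membered ring C as the trisubstituted enoate without touching a stereocentre.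

Step 16
Reactants: 22 methyl ester of the target
Product: 23 target acid CNP0106718.3
Conditions: LiOH, THF/H2O, rt; then 1 M HCl to pH 3
Reagents that add atoms: lithium hydroxide, [Li+].[OH-]
Why: Saponification of the methyl ester followed by acidification should give the free acid.

**Compound list**

1 | (1R,5S)-bicyclo[3.2.0]hept-2-en-6-one | O=C1C[C@@H]2C=CC[C@H]12 | starting material
2 | 2-exo-bromo-3-endo-hydroxybicyclo[3.2.0]heptan-6-one (bridgeheads as in 1) | O=C1C[C@@H]2[C@@H](Br)[C@H](O)C[C@H]12 | intermediate
3 | 2-exo-bromobicyclo[3.2.0]heptane-3,6-dione | O=C1C[C@@H]2[C@@H](Br)C(=O)C[C@H]12 | intermediate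
4 | 3-acetoxybicyclo[3.2.0]hept-2-en-6-one | O=C1C[C@@H]2C=C(OC(C)=O)C[C@H]12 | intermediate
5 | 3-acetoxy-6-(trimethylsilyloxy)bicyclo[3.2.0]hepta-2,6-diene | C[Si](C)(C)OC1=C[C@@H]2C=C(OC(C)=O)C[C@H]12 | intermediate
6 | (E)-3-ethoxyacryloyl chloride | CCO/C=C/C(Cl)=O | starting material
7 | ethynyltrimethylsilane | C#C[Si](C)(C)C | starting material
8 | (E)-1-ethoxy-5-(trimethylsilyl)pent-1-en-4-yn-3-one | CCO/C=C/C(=O)C#C[Si](C)(C)C | intermediate
9 | ene-dione enol acetate: 4 carrying a (Z)-3-oxo-5-(trimethylsilyl)pent-1-en-4-ynyl group at C7 (drawn as the C7-endo, Z isomer that cyclizes) | O=C1[C@H](/C=C\C(=O)C#C[Si](C)(C)C)[C@@H]2C=C(OC(C)=O)C[C@H]12 | intermediate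
10 | tricyclic keto acetate: cyclobutanone (ring A), ring B cyclohexene with tertiary acetate and (trimethylsilyl)ethynyl group, cyclopentanone (ring D); all ring-fusion hydrogens and the acetoxy group on the convex face | O=C1[C@@H]2C=C[C@](OC(C)=O)(C#C[Si](C)(C)C)[C@@H]3C(=O)C[C@H]1[C@H]23 | intermediate
11 | endo-cyclobutanol of 10 | O[C@@H]1[C@@H]2C=C[C@](OC(C)=O)(C#C[Si](C)(C)C)[C@@H]3C(=O)C[C@H]1[C@H]23 | intermediate
12 | exo-cyclobutyl iodide | I[C@H]1[C@@H]2C=C[C@](OC(C)=O)(C#C[Si](C)(C)C)[C@@H]3C(=O)C[C@H]1[C@H]23 | intermediate
13 | n-octylzinc bromide | CCCCCCCC[Zn]Br | starting material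
14 | exo-octyl tricyclic keto acetate | CCCCCCCC[C@H]1[C@@H]2C=C[C@](OC(C)=O)(C#C[Si](C)(C)C)[C@@H]3C(=O)C[C@H]1[C@H]23 | intermediate
15 | methyl enol ether at C3 (E/Z) | CCCCCCCC[C@H]1[C@@H]2C=C[C@](OC(C)=O)(C#C[Si](C)(C)C)[C@@H]3C(=COC)C[C@H]1[C@H]23 | intermediate
16 | C3-exo-aldehyde | CCCCCCCC[C@H]1[C@@H]2C=C[C@](OC(C)=O)(C#C[Si](C)(C)C)[C@@H]3[C@@H](C=O)C[C@H]1[C@H]23 | intermediate
17 | vinyl carbinol (both carbinol epimers) | CCCCCCCC[C@H]1[C@@H]2C=C[C@](OC(C)=O)(C#C[Si](C)(C)C)[C@@H]3[C@@H](C(O)C=C)C[C@H]1[C@H]23 | intermediate
18 | vinyl ketone | CCCCCCCC[C@H]1[C@@H]2C=C[C@](OC(C)=O)(C#C[Si](C)(C)C)[C@@H]3[C@@H](C(=O)C=C)C[C@H]1[C@H]23 | intermediate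
19 | allylic alcohol acetate (Felkin epimer) | CCCCCCCC[C@H]1[C@@H]2C=C[C@](OC(C)=O)(C#C[Si](C)(C)C)[C@@H]3[C@@H]([C@H](O)C=C)C[C@H]1[C@H]23 | intermediate
20 | diol alkyne (tertiary propargylic alcohol, secondary vinyl carbinol) | CCCCCCCC[C@H]1[C@@H]2C=C[C@](O)(C#C)[C@@H]3[C@@H]([C@H](O)C=C)C[C@H]1[C@H]23 | intermediate
21 | hydroxy acrylate (methyl 2-substituted acrylate) | CCCCCCCC[C@H]1[C@@H]2C=C[C@](O)(C(=C)C(=O)OC)[C@@H]3[C@@H]([C@H](O)C=C)C[C@H]1[C@H]23 | intermediate
22 | methyl ester of the target | CCCCCCCC[C@H]1[C@@H]2C=C[C@]3(O)C(C(=O)OC)=C[C@@H](O)[C@H]4C[C@H]1[C@H]2[C@@H]43 | intermediate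
23 | CNP0106718.3 | CCCCCCCC[C@H]1[C@@H]2C=C[C@]3(O)C(C(=O)O)=C[C@@H](O)[C@H]4C[C@H]1[C@H]2[C@@H]43 | target

**Count.** Total: 16 steps. Longest linear sequence: 15 steps (steps 1–4 and 6–16).

**Steps most likely to fail**

1. Step 6 (Proposed new method). Orientation control may be lost: the enol acetate may compete for the beta-carbon, or the silyl enol ether may add to the carbonyl group. The enol acetate may also fail to engage the ketone, leaving the open ene-dione. The fallback sets out from 5 and 8 and comes back at 10. Catalytic TMSOTf (CH2Cl2, −78 °C) should effect only the vinylogous Mukaiyama substitution and give the ene-dione enol acetate 9, now isolated. Lipase-mediated transesterification (Candida antarctica lipase B, n-butanol, MTBE) should free the triketone F1. An amine-catalysed enamine aldol addition (pyrrolidine, AcOH, CH2Cl2) should close ring B to the tertiary alcohol F2. Acetylation (Ac2O, DMAP, Et3N) should return 10.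

2. Step 10. The basic ylide may cause beta-elimination of the tertiary acetate through the ketone enolate, or enolization may outrun olefination of the hindered ketone. The fallback sets out from 14 and comes back at 16. Corey–Chaykovsky epoxidation with the far less basic dimethylsulfoxonium methylide (Me3S(O)I, NaH, DMSO) should give the spiro-epoxide F3, the methylene entering from the convex face. Meinwald rearrangement (MgBr2·OEt2, CH2Cl2, −20 °C) followed by DBU equilibration should give aldehyde 16.

3. Step 14. The acid co-catalyst may ionize or rearrange the tertiary propargylic alcohol, or the acyl-palladium species may be trapped by the neighbouring hydroxyl group. The fallback sets out from 20 and comes back at 23. Ring-closing enyne metathesis (second-generation Grubbs catalyst, ethylene atmosphere, toluene) should close ring C directly to the vinyl diene F4. Lemieux–Johnson cleavage of the terminal vinyl group (OsO4 cat., NaIO4, 2,6-lutidine) should give the enal F5. Pinnick oxidation (NaClO2, NaH2PO4, 2-methyl-2-butene) should give acid 23.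

Further compounds
F1 | step 6 | triketone (drawn as the C7-endo, Z isomer) | O=C1[C@H](/C=C\C(=O)C#C[Si](C)(C)C)[C@@H]2CC(=O)C[C@H]12
F2 | step 6 | tricyclic aldol, free tertiary alcohol of 10 | O=C1[C@@H]2C=C[C@](O)(C#C[Si](C)(C)C)[C@@H]3C(=O)C[C@H]1[C@H]23
F3 | step 10 | spiro-epoxide at C3 | CCCCCCCC[C@H]1[C@@H]2C=C[C@](OC(C)=O)(C#C[Si](C)(C)C)[C@@H]3[C@@]4(CO4)C[C@H]1[C@H]23
F4 | step 14 | tetracyclic diol with vinyl group in place of the carboxyl group | CCCCCCCC[C@H]1[C@@H]2C=C[C@]3(O)C(C=C)=C[C@@H](O)[C@H]4C[C@H]1[C@H]2[C@@H]43
F5 | step 14 | tetracyclic enal | CCCCCCCC[C@H]1[C@@H]2C=C[C@]3(O)C(C=O)=C[C@@H](O)[C@H]4C[C@H]1[C@H]2[C@@H]43
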